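**Retrosynthetic overview**

1. Target 20 comes from 19 by hydrogenolysis of three benzyl ethers (two on the catechol, one on the chroman alcohol), the only protecting groups in the route.
2. The butenolide of 19 is opened into three components joined in one operation: carbon monoxide 17, aryl methyl ynol ether 16 and arylpyruvate 10. A ruthenium-catalysed carbonylative (2+2+1) cycloaddition forms the ring bonds C(aryl)–C(quaternary), O(ring)–C(=O) and C(=O)–C(OMe), the last one closing the ring by reductive elimination. The quaternary stereocentre is set here by a chiral diphosphine.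
3. Enabling feature: in the butenolide the lactone carbonyl carbon is bonded only to the ring oxygen and to the methoxy-bearing sp2 carbon, so it is one molecule of CO. The C(OMe)=C(aryl) pair is an ynol ether whose aryl-bearing carbon is nucleophilic. The quaternary carbon with its ring oxygen, CO2Me and benzyl group is the ketone of an α-ketoester that can chelate the metal.
4. 16 comes from aryl bromide 11 and Weinreb amide 12 through α-methoxy ketone 14 and enol triflate 15. 10 comes from chromene nitrile 1 by Jacobsen epoxidation (sets the chroman stereocentre), benzylic hydrogenolysis of the epoxide, benzylation, nitrile reduction, olefination with 7 and enamide hydrolysis.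
5. Ring order: the benzene rings and the dihydropyran ring of the chroman are bought with 1 and 11; the butenolide is the only ring made, in step 10.

Key step: step 10

Remark: the sense of induction of the chiral diphosphine in step 10 cannot be predicted with confidence; the ligand enantiomer that favours the required configuration at the quaternary carbon is chosen by trial.

**Route**

Step 1
Reactants: 1 2,2-dimethyl-2H-chromene-6-carbonitrile
Product: 2 (3R,4R)-3,4-epoxy-2,2-dimethylchromane-6-carbonitrile
Conditions: (R,R)-(salen)MnCl [salen = N,N'-bis(3,5-di-tert-butylsalicylidene)-1,2-cyclohexanediamine dianion] (3 mol %), 4-phenylpyridine N-oxide (10 mol %), aq. NaOCl (pH 11.3), CH2Cl2, 0 °C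
Reagents that add atoms: sodium hypochlorite, [Na+].[O-]Cl
Why: Jacobsen epoxidation, for which 2,2-dimethylchromenes are the best substrate class; the (R,R)-catalyst, mirror image of the one that converts this nitrile into the (3S,4S)-epoxide, delivers oxygen to one face of the cis-alkene and so sets both ring carbons as (3R,4R).

Step 2
Reactants: 2 (3R,4R)-3,4-epoxy-2,2-dimethylchromane-6-carbonitrile
Product: 3 (3R)-3-hydroxy-2,2-dimethylchromane-6-carbonitrile
Conditions: H2 (1 atm), 10% Pd/C, EtOAc, rt
Reagents that add atoms: none
Why: catalytic hydrogenolysis of a benzylic epoxide cleaves only the benzylic C4–O bond, so C4 becomes CH2 while the C3–O bond and its (3R) configuration are untouched, and the aryl nitrile is reduced far more slowly under neutral conditions at 1 atm.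

Step 3
Reactants: 3 (3R)-3-hydroxy-2,2-dimethylchromane-6-carbonitrile
Product: 4 (3R)-3-(benzyloxy)-2,2-dimethylchromane-6-carbonitrile
Conditions: NaH, BnBr, n-Bu4NI (cat.), DMF, 0 °C to rt
Reagents that add atoms: benzyl bromide, BrCc1ccccc1
Why: Williamson ether synthesis on the sodium alkoxide (iodide catalysis for the hindered secondary alcohol); the stereocentre is not involved and the aryl nitrile has no acidic hydrogen.

Step 4
Reactants: 4 (3R)-3-(benzyloxy)-2,2-dimethylchromane-6-carbonitrile
Product: 6 (3R)-3-(benzyloxy)-2,2-dimethylchromane-6-carbaldehyde, via N-aluminio aldimine 5 (not isolated)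
Conditions: i-Bu2AlH, toluene, −78 °C; then 1 M HCl, 0 °C
Reagents that add atoms: water, O
Why: partial reduction of a nitrile with i-Bu2AlH stops at the N-aluminated aldimine at low temperature, and aqueous acid hydrolyses it to the aldehyde; the benzyl ether and the chroman are inert.

Step 5
Reactants: 6 (3R)-3-(benzyloxy)-2,2-dimethylchromane-6-carbaldehyde; 7 methyl 2-[(tert-butoxycarbonyl)amino]-2-(dimethoxyphosphoryl)acetate
Product: 8 methyl (Z)-3-[(3R)-3-(benzyloxy)-2,2-dimethylchroman-6-yl]-2-[(tert-butoxycarbonyl)amino]acrylate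
Conditions: DBU, CH2Cl2, 0 °C to rt
Reagents that add atoms: none
Why: Horner–Wadsworth–Emmons olefination of an aromatic aldehyde with an N-acyl phosphonoglycinate under mild amidine base gives the dehydroamino ester, normally as the (Z)-isomer; the alkene geometry is of no consequence later.

Step 6
Reactants: 8 methyl (Z)-3-[(3R)-3-(benzyloxy)-2,2-dimethylchroman-6-yl]-2-[(tert-butoxycarbonyl)amino]acrylate
Product: 10 methyl 3-[(3R)-3-(benzyloxy)-2,2-dimethylchroman-6-yl]-2-oxopropanoate, via free enamino ester 9 (not isolated)
Conditions: TFA, CH2Cl2, 0 °C to rt; then H2O, THF, rt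
Reagents that add atoms: water, O
Why: acidolysis of the Boc group frees a primary enamine that tautomerises to the α-imino ester, and water hydrolyses it to the α-ketoester (enamide hydrolysis); the methyl ester, the alkyl benzyl ether and the chroman tolerate TFA at room temperature.

Step 7
Reactants: 11 1,2-bis(benzyloxy)-4-bromobenzene; 12 N,2-dimethoxy-N-methylacetamide
Product: 14 1-[3,4-bis(benzyloxy)phenyl]-2-methoxyethan-1-one, via aryllithium 13 (not isolated)
Conditions: n-BuLi, THF, −78 °C; then 12, −78 to 0 °C; aq. NH4Cl
Reagents that add atoms: none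
Why: bromine–lithium exchange followed by Weinreb ketone synthesis; the chelated tetrahedral adduct survives until work-up and so prevents double addition.

Step 8
Reactants: 14 1-[3,4-bis(benzyloxy)phenyl]-2-methoxyethan-1-one
Product: 15 (Z)-1-[3,4-bis(benzyloxy)phenyl]-2-methoxyethenyl trifluoromethanesulfonate
Conditions: LiN(SiMe3)2, THF, −78 °C; then PhNTf2, DMPU, −78 °C to rt; aq. NH4Cl
Reagents that add atoms: N-phenylbis(trifluoromethanesulfonimide), O=S(=O)(N(c1ccccc1)S(=O)(=O)C(F)(F)F)C(F)(F)F
Why: the ketone can enolise only towards the methoxymethyl group, the lithium-chelated (Z)-enolate is O-triflated (enol triflate formation), and this geometry places the vinyl hydrogen anti to the triflate.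

Step 9
Reactants: 15 (Z)-1-[3,4-bis(benzyloxy)phenyl]-2-methoxyethenyl trifluoromethanesulfonate
Product: 16 1,2-bis(benzyloxy)-4-(methoxyethynyl)benzene
Conditions: KOtBu, THF, −78 °C
Reagents that add atoms: none
Why: anti E2 elimination of triflate from a β-alkoxy enol triflate is an established route from α-alkoxy ketones to 1-alkynyl ethers, and the low temperature protects the ynol ether, which is isolated on base-washed silica and used promptly.

Step 10
Reactants: 10 methyl 3-[(3R)-3-(benzyloxy)-2,2-dimethylchroman-6-yl]-2-oxopropanoate; 16 1,2-bis(benzyloxy)-4-(methoxyethynyl)benzene; 17 carbon monoxide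
Product: 19 methyl (2R)-2-{[(3R)-3-(benzyloxy)-2,2-dimethylchroman-6-yl]methyl}-3-[3,4-bis(benzyloxy)phenyl]-4-methoxy-5-oxo-2,5-dihydrofuran-2-carboxylate, via oxaruthenacyclopentene 18 (not isolated)
Conditions: Ru3(CO)12 (5 mol %), DIFLUORPHOS [5,5'-bis(diphenylphosphino)-2,2,2',2'-tetrafluoro-4,4'-bi-1,3-benzodioxole] (15 mol %, whichever enantiomer leads to the 2R configuration of 19), CO (5 atm), toluene, 140 °C, slow addition of 16 (1.5 equiv)
Reagents that add atoms: none
Why: Proposed new method: a zerovalent ruthenium carbonyl–diphosphine fragment, formed from Ru3(CO)12 under CO, binds the 1,2-dicarbonyl unit of 10 and undergoes oxidative cyclisation with 16 in which the nucleophilic aryl-bearing alkyne carbon attacks the ketone carbon to give oxaruthenacyclopentene 18 (Ru–O and Ru–C(OMe) bonds); CO then inserts into the Ru–O bond to give a six-membered ruthenium alkoxycarbonyl, and C(acyl)–C(vinyl) reductive elimination joins the lactone carbonyl carbon to the methoxy-bearing carbon, closes the ring and returns zerovalent ruthenium. The closest known reaction type is the Ru3(CO)12-catalysed intermolecular carbonylative (2+2+1) cycloaddition (hetero-Pauson–Khand reaction) of α-ketoesters with alkenes or alkynes and CO; an ynol ether as the two-carbon partner and asymmetric induction by a chiral ligand are the parts that go beyond it. The single ring formed, the five-membered butenolide, closes in a formal (2+2+1) mode from three components, its last bond by reductive elimination from the six-membered metallacycle. The quaternary stereocentre is created in the oxidative cyclisation and is controlled by the C2-symmetric diphosphine on ruthenium, which differentiates the two faces of the chelated ketone; the distant chroman centre has no say, so the outcome is pure catalyst control. The step needs regioselectivity (aryl-bearing carbon to the ketone carbon, methoxy-bearing carbon to CO), secured by the ketene-acetal-like polarisation of the ynol ether matched with the electrophilic ketone carbon, and chemoselectivity for the ketone over the two ester carbonyls, secured by its higher electrophilicity and by chelation through the neighbouring ester. The methyl ynol ether carries no β-hydrogen on its alkoxy group, so the thermal retro-ene route to a ketene is closed at the reaction temperature.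

Step 11
Reactants: 19 methyl (2R)-2-{[(3R)-3-(benzyloxy)-2,2-dimethylchroman-6-yl]methyl}-3-[3,4-bis(benzyloxy)phenyl]-4-methoxy-5-oxo-2,5-dihydrofuran-2-carboxylate
Product: 20 methyl (2R)-3-(3,4-dihydroxyphenyl)-2-{[(3R)-3-hydroxy-2,2-dimethylchroman-6-yl]methyl}-4-methoxy-5-oxo-2,5-dihydrofuran-2-carboxylate
Conditions: H2 (1 atm), 10% Pd/C, EtOAc/MeOH, rt
Reagents that add atoms: none
Why: hydrogenolysis of two aryl benzyl ethers and one alkyl benzyl ether under neutral conditions; the tetrasubstituted, donor–acceptor butenolide alkene, the methyl ester, the enol methyl ether and both stereocentres should not be touched.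

**Compound list**

1 | 2,2-dimethyl-2H-chromene-6-carbonitrile | CC1(C)C=Cc2cc(C#N)ccc2O1 | starting material
2 | (3R,4R)-3,4-epoxy-2,2-dimethylchromane-6-carbonitrile | CC1(C)Oc2ccc(C#N)cc2[C@H]3O[C@@H]13 | intermediate
3 | (3R)-3-hydroxy-2,2-dimethylchromane-6-carbonitrile | N#Cc1ccc2c(c1)C[C@@H](O)C(C)(C)O2 | intermediate
4 | (3R)-3-(benzyloxy)-2,2-dimethylchromane-6-carbonitrile | N#Cc1ccc2c(c1)C[C@@H](OCc1ccccc1)C(C)(C)O2 | intermediate
5 | N-(diisobutylaluminio) aldimine of 6 (not isolated) | CC(C)C[Al](CC(C)C)N=Cc1ccc2c(c1)C[C@@H](OCc1ccccc1)C(C)(C)O2 | intermediate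
6 | (3R)-3-(benzyloxy)-2,2-dimethylchromane-6-carbaldehyde | O=Cc1ccc2c(c1)C[C@@H](OCc1ccccc1)C(C)(C)O2 | intermediate
7 | methyl 2-[(tert-butoxycarbonyl)amino]-2-(dimethoxyphosphoryl)acetate (racemic) | COC(=O)C(NC(=O)OC(C)(C)C)P(=O)(OC)OC | starting material
8 | methyl (Z)-3-[(3R)-3-(benzyloxy)-2,2-dimethylchroman-6-yl]-2-[(tert-butoxycarbonyl)amino]acrylate | COC(=O)/C(NC(=O)OC(C)(C)C)=C/c1ccc2c(c1)C[C@@H](OCc1ccccc1)C(C)(C)O2 | intermediate
9 | methyl (Z)-2-amino-3-[(3R)-3-(benzyloxy)-2,2-dimethylchroman-6-yl]acrylate (not isolated; in equilibrium with the α-imino ester) | COC(=O)/C(N)=C/c1ccc2c(c1)C[C@@H](OCc1ccccc1)C(C)(C)O2 | intermediate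
10 | methyl 3-[(3R)-3-(benzyloxy)-2,2-dimethylchroman-6-yl]-2-oxopropanoate (keto form drawn; in equilibrium with its enol) | COC(=O)C(=O)Cc1ccc2c(c1)C[C@@H](OCc1ccccc1)C(C)(C)O2 | intermediate
11 | 1,2-bis(benzyloxy)-4-bromobenzene | Brc1ccc(OCc2ccccc2)c(OCc2ccccc2)c1 | starting material
12 | N,2-dimethoxy-N-methylacetamide | COCC(=O)N(C)OC | starting material
13 | [3,4-bis(benzyloxy)phenyl]lithium (not isolated) | [Li]c1ccc(OCc2ccccc2)c(OCc2ccccc2)c1 | intermediate
14 | 1-[3,4-bis(benzyloxy)phenyl]-2-methoxyethan-1-one | COCC(=O)c1ccc(OCc2ccccc2)c(OCc2ccccc2)c1 | intermediate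
15 | (Z)-1-[3,4-bis(benzyloxy)phenyl]-2-methoxyethenyl trifluoromethanesulfonate | CO/C=C(\OS(=O)(=O)C(F)(F)F)c1ccc(OCc2ccccc2)c(OCc2ccccc2)c1 | intermediate
16 | 1,2-bis(benzyloxy)-4-(methoxyethynyl)benzene | COC#Cc1ccc(OCc2ccccc2)c(OCc2ccccc2)c1 | intermediate
17 | carbon monoxide | [C-]#[O+] | starting material
18 | oxaruthenacyclopentene from oxidative cyclisation of 10 and 16 (not isolated; CO and diphosphine ligands on ruthenium omitted) | COC(=O)[C@]1(Cc2ccc3c(c2)C[C@@H](OCc2ccccc2)C(C)(C)O3)O[Ru]C(OC)=C1c1ccc(OCc2ccccc2)c(OCc2ccccc2)c1 | intermediate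
19 | methyl (2R)-2-{[(3R)-3-(benzyloxy)-2,2-dimethylchroman-6-yl]methyl}-3-[3,4-bis(benzyloxy)phenyl]-4-methoxy-5-oxo-2,5-dihydrofuran-2-carboxylate | COC(=O)[C@]1(Cc2ccc3c(c2)C[C@@H](OCc2ccccc2)C(C)(C)O3)OC(=O)C(OC)=C1c1ccc(OCc2ccccc2)c(OCc2ccccc2)c1 | intermediate
20 | methyl (2R)-3-(3,4-dihydroxyphenyl)-2-{[(3R)-3-hydroxy-2,2-dimethylchroman-6-yl]methyl}-4-methoxy-5-oxo-2,5-dihydrofuran-2-carboxylate | COC(=O)[C@]1(Cc2ccc3c(c2)C[C@@H](O)C(C)(C)O3)OC(=O)C(OC)=C1c1ccc(O)c(O)c1 | target

**Step count and risks**

Total step count: 11 (steps 1–6 to ketoester 10, steps 7–9 to ynol ether 16, steps 10 and 11).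
Longest linear sequence: 8 steps (1 to 20 through steps 1–6, 10 and 11).

Steps most likely to fail:

Step 10. What may go wrong:
- weak enantiofacial discrimination in the oxidative cyclisation at 140 °C;
- consumption of the ynol ether by addition of the enol tautomer of 10 or by alkyne–alkyne–CO cyclisation;
- slow keto–enol equilibration of the arylpyruvate, which must react through its keto form;
- leakage of regiochemistry if the aryl group overrides the polarisation by oxygen.

The fallback sets out from 10 and comes back to the route at 19, using known chemistry throughout. Compound 10 serves as the electrophile in a copper-bisoxazoline catalysed enantioselective Mukaiyama aldol addition to an α-ketoester. The nucleophile, methyl (Z)-3-[3,4-bis(benzyloxy)phenyl]-2-[(tert-butyldimethylsilyl)oxy]acrylate F1, is made from commercial 3,4-bis(benzyloxy)benzaldehyde and methyl 2-[(tert-butyldimethylsilyl)oxy]-2-(dimethoxyphosphoryl)acetate (LiN(SiMe3)2, THF, −78 °C to rt, Horner–Wadsworth–Emmons olefination). F1 and 10 are combined with Cu(OTf)2 and (R,R)-2,2'-isopropylidenebis(4-tert-butyl-2-oxazoline) (10–20 mol %, CH2Cl2, −78 to −20 °C). Divalent copper chelates the two adjacent carbonyl oxygens of 10 and the ligand shields one face of the ketone; the ligand enantiomer is chosen by analogy with the established sense of induction for pyruvate esters. Work-up with 1 M HCl in THF removes the silyl group and should give dimethyl (2R)-2-{[(3R)-3-(benzyloxy)-2,2-dimethylchroman-6-yl]methyl}-3-[3,4-bis(benzyloxy)phenyl]-2-hydroxy-4-oxopentanedioate F2, as a mixture at C3 that is of no consequence. Catalytic p-TsOH in toluene at 50 °C closes the lactone with loss of methanol and enolisation to methyl (2R)-2-{[(3R)-3-(benzyloxy)-2,2-dimethylchroman-6-yl]methyl}-3-[3,4-bis(benzyloxy)phenyl]-4-hydroxy-5-oxo-2,5-dihydrofuran-2-carboxylate F3. O-Methylation of the acidic enol with Me3SiCHN2 (toluene/MeOH, 0 °C) then gives 19. In this fallback the ring closes by lactonisation and the quaternary centre is set in the aldol step.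

Step 9. What may go wrong: attack of tert-butoxide at sulfur instead of E2 elimination, and acid-catalysed hydration or oligomerisation of the electron-rich ynol ether during isolation.

The fallback sets out from 11 and comes back at 16. Lithium methoxyacetylide F4, generated from chloroacetaldehyde dimethyl acetal and LiNEt2 (3 equiv, THF, 0 °C), is transmetalated with ZnCl2 to (methoxyethynyl)zinc chloride F5. Negishi coupling with 11 (Pd[P(t-Bu)3]2, a zerovalent palladium catalyst, THF, 50 °C) forms the aryl–alkyne bond directly. The solution of 16 is filtered through basic alumina and used at once in step 10.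

Step 6. What may go wrong: stalling at the enamine/imine stage, or acid-promoted aldol self-condensation of the liberated arylpyruvate.

The fallback sets out from 6 and comes back at 10. Horner–Wadsworth–Emmons olefination of 6 with methyl 2-[(tert-butyldimethylsilyl)oxy]-2-(dimethoxyphosphoryl)acetate (LiN(SiMe3)2, THF, −78 °C to rt) gives the silyl enol ether methyl (Z)-3-[(3R)-3-(benzyloxy)-2,2-dimethylchroman-6-yl]-2-[(tert-butyldimethylsilyl)oxy]acrylate F6. Buffered fluoride (CsF, AcOH, MeCN, 0 °C) then releases 10 under nearly neutral conditions.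

**Further compounds**

F1 | step 10 | methyl (Z)-3-[3,4-bis(benzyloxy)phenyl]-2-[(tert-butyldimethylsilyl)oxy]acrylate | COC(=O)/C(O[Si](C)(C)C(C)(C)C)=C/c1ccc(OCc2ccccc2)c(OCc2ccccc2)c1
F2 | step 10 | dimethyl (2R)-2-{[(3R)-3-(benzyloxy)-2,2-dimethylchroman-6-yl]methyl}-3-[3,4-bis(benzyloxy)phenyl]-2-hydroxy-4-oxopentanedioate (mixture at C3) | COC(=O)C(=O)C(c1ccc(OCc2ccccc2)c(OCc2ccccc2)c1)[C@](O)(Cc1ccc2c(c1)C[C@@H](OCc1ccccc1)C(C)(C)O2)C(=O)OC
F3 | step 10 | methyl (2R)-2-{[(3R)-3-(benzyloxy)-2,2-dimethylchroman-6-yl]methyl}-3-[3,4-bis(benzyloxy)phenyl]-4-hydroxy-5-oxo-2,5-dihydrofuran-2-carboxylate | COC(=O)[C@]1(Cc2ccc3c(c2)C[C@@H](OCc2ccccc2)C(C)(C)O3)OC(=O)C(O)=C1c1ccc(OCc2ccccc2)c(OCc2ccccc2)c1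
F4 | step 9 | lithium methoxyacetylide | [Li]C#COC
F5 | step 9 | (methoxyethynyl)zinc chloride | COC#C[Zn]Cl
F6 | step 6 | methyl (Z)-3-[(3R)-3-(benzyloxy)-2,2-dimethylchroman-6-yl]-2-[(tert-butyldimethylsilyl)oxy]acrylate | COC(=O)/C(O[Si](C)(C)C(C)(C)C)=C/c1ccc2c(c1)C[C@@H](OCc1ccccc1)C(C)(C)O2
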